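I started from the vessel: the earlier runs came from a closed stirred flask, and grey stays in that flask at spring's charges and merely runs longer than they did, green and amber are flow tanks, and red is a stirred flask with Ptn dosed in.

| setting | spring | summer | midnight | grey | green | amber | red |
|---|---|---|---|---|---|---|---|
| Sub | 0.050 M | 0.050 M | 0.050 M | 0.050 M | 0.050 M | 0.050 M | 0.050 M |
| Ptn | 1.2 equiv | 1.2 equiv | 1.2 equiv | 1.20 equiv | 1.20 equiv | 1.20 equiv | 1.20 equiv (fed, over 2.00 min) |
| Cat | 0.5 mol% | 0.34 mol% | 0.75 mol% | 0.5 mol% | 0.5 mol% | 0.5 mol% | 0.5 mol% |
| remark | run made earlier | run made earlier | run made earlier | everything together in a closed stirred flask, run for 2.5 min | one stirred flow tank at steady state, fed with the mixture as stated, mean residence time 2.5 min | a single well-mixed tank run continuously and read at steady state, 25.0 min in it on average | a stirred flask in which Ptn is dosed at a steady rate over 2.00 min without added volume, worked up at 2.5 min |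
| time |  |  |  | 2.5 min |  |  | 2.5 min |

- spring (time / s: Pdt / %, Sub / %): 10.0: 4.4, 94.5; 15.0: 5.9, 93.9; 25.0: 9.0, 91.8; 50.0: 11.2, 88.0; 90.0: 14.3, 85.7
- summer (time / s: Pdt / %, Sub / %): 10.0: 3.5, 95.7; 15.0: 5.4, 95.3; 25.0: 6.2, 92.7; 50.0: 9.0, 90.1; 90.0: 12.6, 88.0
- midnight (time / s: Pdt / %, Sub / %): 10.0: 6.5, 93.4; 15.0: 8.0, 92.5; 25.0: 9.9, 89.9; 50.0: 13.6, 87.0; 90.0: 16.4, 83.4

(scatter of a reading: 0.5 percentage points)

- the stated concentrations are those of everything mixed, before any reaction; amounts are the same in each set-up
- the earlier runs were read with a standard deviation of 0.5 percentage points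
- the feed brings no volume worth counting
- the earlier runs were made in a closed, stirred flask

1. the set-up with the highest amount of Pdt at the outlet or at the end, in percent of the Sub put in ("none" if the first two lie within 2 percentage points) (grey / green / amber / red / none)
2. amount of Pdt at the outlet or at the end, in percent of the Sub put in, grey
3. amount of Pdt at the outlet or at the end, in percent of the Sub put in, green
4. amount of Pdt at the outlet or at the end, in percent of the Sub put in, amber
5. amount of Pdt at the outlet or at the end, in percent of the Sub put in, red

In the closed flask, Pdt rose by about equal steps for equal factors of time. So I read one quantity from the spring run: 4.5 percentage points of Pdt, counted on Sub (the limiting reagent), each time the elapsed time is multiplied by e. I called this the reach. Summer gave 4.1 points and midnight 4.5 points, each read with a scatter of about 0.32 points.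

Loading came first. The curves lay together against Cat times time, so I let a factor in Cat act as the same factor in time:

midnight at 90.0 s = 14.3 % + reach × ln(0.75/0.5) = 16.1 %

The reading was 16.4 %. Time came next:

grey = 14.3 % + reach × ln(2.5 min/90.0 s) = 16.6 %

For the tanks I committed to no number. Ten times the time is worth 10 points in a closed flask, but a tank keeps receiving fresh Cat. For red I had nothing either, since the runs held Ptn at one charge.

The forecast said 18 % for grey, 12.5 % for green, 32 % for amber and 15 % for red, with amber best, reading the catalyst as “slowed strongly as product builds”.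

Grey gave 16.6 %, green 19.5 %, amber 47.9 % and red 5.50 %, so amber gave more than any other.

    Ptn + Cat → Ptn.Cat (k = 28.0 M⁻¹ s⁻¹)
    Sub + Ptn.Cat ⇌ Int (K = 51.0 M⁻¹, k = 380 M⁻¹ s⁻¹)
    Int → Cat + Pdt (k = 240 s⁻¹)
    2 Cat → Zed (k = 310 M⁻¹ s⁻¹)

Red reached 9.53 % when the dose went in over 0.750 min instead of 2.00 min. Its shortfall against grey, 11 points, came to 2.47 reaches. Carried forward from red's 5.50 %, the reach gave 15.9 % at 25.0 min, and red left that long stood at 17.3 %.

(The readings stem from a simulated flask on assumed constants; noise was put on by code.)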